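**Retrosynthetic overview**
1. The target comes from its 5,7-bis-MOM ether by mild acidic unmasking in the last step.
2. Ring C, the only ring built, is closed at O1–C2 by a catalytic enantioselective 6-endo oxa-Michael cyclisation of a 2'-hydroxychalcone. This is the new method and it sets C2 as (S).
3. In that chalcone only the phenol beside the ring-A methyl is free, so closure can give only the 8-methyl-6-prenyl pattern.
4. Both prenyl groups are installed in one twofold Suzuki–Miyaura coupling on a chalcone carrying iodine on ring A and bromine on ring B.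
5. That chalcone comes from a Claisen–Schmidt condensation of 3-bromo-4-methoxybenzaldehyde with iodinated, bis-MOM-protected 3-methylphloroacetophenone; rings A and B are bought as arenes.

Assumption: 1-(2,4,6-trihydroxy-3-methylphenyl)ethan-1-one (1) is bought as a catalogue compound.
Assumption: the sense of induction of the new catalyst in step 5 cannot be predicted with certainty; the catalyst can be derived from either hand of tert-leucine, and its enantiomer is chosen after a first run to give the (2S) product.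

Catalyst for step 5 (preformed, not a route compound, drawn without its configuration), called "the BIMP catalyst" below: 1-[3,5-bis(trifluoromethyl)phenyl]-3-(3,3-dimethyl-1-{[tris(4-methoxyphenyl)-λ5-phosphanylidene]amino}butan-2-yl)thiourea, CC(C)(C)C(NC(=S)Nc1cc(C(F)(F)F)cc(C(F)(F)F)c1)CN=P(c1ccc(OC)cc1)(c1ccc(OC)cc1)c1ccc(OC)cc1

**Route**

Step 1
Reactants: 1 1-(2,4,6-trihydroxy-3-methylphenyl)ethan-1-one
Product: 3 1-[2-hydroxy-4,6-bis(methoxymethoxy)-3-methylphenyl]ethan-1-one, via 4-O-MOM monoether 2 (not isolated)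
Conditions: MOMCl (2.1 equiv), i-Pr2NEt (2.5 equiv), CH2Cl2, 0 °C to rt, 3 h; chromatography
Reagents that add atoms: chloromethyl methyl ether (MOMCl), COCCl
Why: Williamson-type O-alkylation (MOM protection) in which the unchelated para hydroxyl reacts first and then the ortho hydroxyl flanked by H, while the ortho hydroxyl flanked by methyl stays free because it is more hindered and held in the methyl-buttressed hydrogen bond to the acetyl carbonyl.

Step 2
Reactants: 3 1-[2-hydroxy-4,6-bis(methoxymethoxy)-3-methylphenyl]ethan-1-one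
Product: 4 1-[2-hydroxy-5-iodo-4,6-bis(methoxymethoxy)-3-methylphenyl]ethan-1-one
Conditions: NIS (1.05 equiv), DMF, 0 °C to rt, dark, 2 h
Reagents that add atoms: N-iodosuccinimide (NIS), O=C1CCC(=O)N1I
Why: Electrophilic aromatic iodination at the only ring C–H, which is para to the free phenol and ortho to two alkoxy groups, under neutral conditions that leave the MOM acetals untouched.

Step 3
Reactants: 4 1-[2-hydroxy-5-iodo-4,6-bis(methoxymethoxy)-3-methylphenyl]ethan-1-one; 5 3-bromo-4-methoxybenzaldehyde
Product: 7 (2E)-3-(3-bromo-4-methoxyphenyl)-1-[2-hydroxy-5-iodo-4,6-bis(methoxymethoxy)-3-methylphenyl]prop-2-en-1-one, via racemic aldol adduct 6 (not isolated)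
Conditions: KOH (50% aq, 10 equiv), EtOH, 0 °C to rt, 36 h; then citric acid to pH 5
Reagents that add atoms: none
Why: Claisen–Schmidt condensation (crossed aldol, then E1cB dehydration) of a methyl ketone with a non-enolisable aldehyde gives only the (E)-enone, and aryl halides and MOM ethers are inert to KOH at room temperature.

Step 4
Reactants: 7 (2E)-3-(3-bromo-4-methoxyphenyl)-1-[2-hydroxy-5-iodo-4,6-bis(methoxymethoxy)-3-methylphenyl]prop-2-en-1-one; 8 4,4,5,5-tetramethyl-2-(3-methylbut-2-en-1-yl)-1,3,2-dioxaborolane (prenyl-Bpin, two equivalents react)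
Product: 10 (2E)-1-[2-hydroxy-4,6-bis(methoxymethoxy)-3-methyl-5-(3-methylbut-2-en-1-yl)phenyl]-3-[4-methoxy-3-(3-methylbut-2-en-1-yl)phenyl]prop-2-en-1-one, via mono-prenylated bromochalcone 9 (not isolated)
Conditions: 8 (3.5 equiv), Pd(dppf)Cl2 (10 mol%), K3PO4 (2 M aq, 5 equiv), THF, 60 °C, Ar, 12 h
Reagents that add atoms: none
Why: Twofold Suzuki–Miyaura coupling in which zerovalent palladium inserts into C–I and then C–Br, the chelating dppf ligand lets the prenyl–palladium intermediate equilibrate (σ–π–σ) to the less hindered primary σ-prenyl form before reductive elimination so that the linear prenyl arene forms at both sites, and the chalcone survives because under base it rests as its phenoxide instead of cyclising.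

Step 5
Reactants: 10 (2E)-1-[2-hydroxy-4,6-bis(methoxymethoxy)-3-methyl-5-(3-methylbut-2-en-1-yl)phenyl]-3-[4-methoxy-3-(3-methylbut-2-en-1-yl)phenyl]prop-2-en-1-one
Product: 11 (2S)-5,7-bis(methoxymethoxy)-2-[4-methoxy-3-(3-methylbut-2-en-1-yl)phenyl]-8-methyl-6-(3-methylbut-2-en-1-yl)-2,3-dihydro-4H-chromen-4-one
Conditions: BIMP catalyst (10 mol%) of the handedness that delivers (2S)-11, PhMe (0.05 M), 4 Å MS, −20 °C, 48–72 h; AcOH (0.3 equiv) at −20 °C before full conversion; silica filtration
Reagents that add atoms: none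
Why: Proposed new method: a bifunctional iminophosphorane–thiourea (BIMP) superbase catalyses the enantioselective 6-endo-trig intramolecular oxa-Michael addition of an unactivated 2'-hydroxychalcone; the iminophosphorane, far more basic than a cinchona amine, fully deprotonates the hydrogen-bonded 2'-phenol to a tight phenoxide/aminophosphonium ion pair, the thiourea N–H bonds clamp the enone carbonyl (already twisted out of the ring-A plane by the 6'-OMOM group, which places the phenoxide oxygen over C-β), the C–O bond forms on one enantiotopic face of the (E)-alkene inside this chiral pocket to set C2 as (S), and the aminophosphonium N–H protonates the enolate to release the flavanone; because the product has no phenol and its C3–H is far less acidic than the substrate OH, the base rests on unreacted chalcone and does not reopen and racemise the product until late conversion, hence the low temperature and acid quench; the closest known reaction types are BIMP-catalysed enantioselective intramolecular oxa-Michael additions of alcohols to α,β-unsaturated esters and amides and cinchona–thiourea-catalysed oxa-Michael cyclisation of α-carboxy-activated 2'-hydroxychalcones.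

Step 6
Reactants: 11 (2S)-5,7-bis(methoxymethoxy)-2-[4-methoxy-3-(3-methylbut-2-en-1-yl)phenyl]-8-methyl-6-(3-methylbut-2-en-1-yl)-2,3-dihydro-4H-chromen-4-one
Product: 13 (2S)-5,7-dihydroxy-2-[4-methoxy-3-(3-methylbut-2-en-1-yl)phenyl]-8-methyl-6-(3-methylbut-2-en-1-yl)-2,3-dihydro-4H-chromen-4-one, via 5-hydroxy-7-O-MOM flavanone 12 (not isolated)
Conditions: HCl (3 M aq)/MeOH 1:10, 40 °C, 2–4 h (TLC control); NaHCO3 work-up
Reagents that add atoms: none
Why: Acid-catalysed acetal exchange of the MOM ethers with methanol (the carbonyl-chelated 5-O-MOM group first, then the 7-O-MOM group) runs without base, so the C2 stereocentre, which is labile only through base-mediated retro-oxa-Michael opening, is kept, and dilute acid for a short time leaves the prenyl alkenes uncyclised.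

**Compound list**
1 | 1-(2,4,6-trihydroxy-3-methylphenyl)ethan-1-one | CC(=O)c1c(O)cc(O)c(C)c1O | starting material
2 | 1-[2,6-dihydroxy-4-(methoxymethoxy)-3-methylphenyl]ethan-1-one | CC(=O)c1c(O)cc(OCOC)c(C)c1O | intermediate
3 | 1-[2-hydroxy-4,6-bis(methoxymethoxy)-3-methylphenyl]ethan-1-one | CC(=O)c1c(OCOC)cc(OCOC)c(C)c1O | intermediate
4 | 1-[2-hydroxy-5-iodo-4,6-bis(methoxymethoxy)-3-methylphenyl]ethan-1-one | CC(=O)c1c(OCOC)c(I)c(OCOC)c(C)c1O | intermediate
5 | 3-bromo-4-methoxybenzaldehyde | COc1ccc(C=O)cc1Br | starting material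
6 | 3-(3-bromo-4-methoxyphenyl)-3-hydroxy-1-[2-hydroxy-5-iodo-4,6-bis(methoxymethoxy)-3-methylphenyl]propan-1-one (racemic) | COc1ccc(C(O)CC(=O)c2c(OCOC)c(I)c(OCOC)c(C)c2O)cc1Br | intermediate
7 | (2E)-3-(3-bromo-4-methoxyphenyl)-1-[2-hydroxy-5-iodo-4,6-bis(methoxymethoxy)-3-methylphenyl]prop-2-en-1-one | COc1ccc(/C=C/C(=O)c2c(OCOC)c(I)c(OCOC)c(C)c2O)cc1Br | intermediate
8 | 4,4,5,5-tetramethyl-2-(3-methylbut-2-en-1-yl)-1,3,2-dioxaborolane | CC(C)=CCB1OC(C)(C)C(C)(C)O1 | starting material
9 | (2E)-3-(3-bromo-4-methoxyphenyl)-1-[2-hydroxy-4,6-bis(methoxymethoxy)-3-methyl-5-(3-methylbut-2-en-1-yl)phenyl]prop-2-en-1-one | COc1ccc(/C=C/C(=O)c2c(OCOC)c(CC=C(C)C)c(OCOC)c(C)c2O)cc1Br | intermediate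
10 | (2E)-1-[2-hydroxy-4,6-bis(methoxymethoxy)-3-methyl-5-(3-methylbut-2-en-1-yl)phenyl]-3-[4-methoxy-3-(3-methylbut-2-en-1-yl)phenyl]prop-2-en-1-one | COc1ccc(/C=C/C(=O)c2c(OCOC)c(CC=C(C)C)c(OCOC)c(C)c2O)cc1CC=C(C)C | intermediate
11 | (2S)-5,7-bis(methoxymethoxy)-2-[4-methoxy-3-(3-methylbut-2-en-1-yl)phenyl]-8-methyl-6-(3-methylbut-2-en-1-yl)-2,3-dihydro-4H-chromen-4-one | COc1ccc([C@@H]2CC(=O)c3c(OCOC)c(CC=C(C)C)c(OCOC)c(C)c3O2)cc1CC=C(C)C | intermediate
12 | (2S)-5-hydroxy-7-(methoxymethoxy)-2-[4-methoxy-3-(3-methylbut-2-en-1-yl)phenyl]-8-methyl-6-(3-methylbut-2-en-1-yl)-2,3-dihydro-4H-chromen-4-one | COc1ccc([C@@H]2CC(=O)c3c(O)c(CC=C(C)C)c(OCOC)c(C)c3O2)cc1CC=C(C)C | intermediate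
13 | (2S)-5,7-dihydroxy-2-[4-methoxy-3-(3-methylbut-2-en-1-yl)phenyl]-8-methyl-6-(3-methylbut-2-en-1-yl)-2,3-dihydro-4H-chromen-4-one | COc1ccc([C@@H]2CC(=O)c3c(O)c(CC=C(C)C)c(O)c(C)c3O2)cc1CC=C(C)C | target

**Totals**
Total step count: 6.
Longest linear sequence: 6 steps (1 → 3 → 4 → 7 → 10 → 11 → 13).

**Three steps most likely to fail**

Step 1 (regioselective bis-protection). The risk is that the second MOM group goes partly onto the methyl-flanked hydroxyl; that isomer would lead on to the 6-methyl-8-prenyl flavanone. The structure of 3 is checked by NOE (ring H to both OCH2O groups, methyl to only one). The fallback sets out from 1 and comes back at 3. Compound 1 is protected exhaustively (NaH, excess MOMCl, DMF, 0 °C) to the tris-ether 1-[2,4,6-tris(methoxymethoxy)-3-methylphenyl]ethan-1-one F1. A single ortho MOM group is then removed under carbonyl-chelation control (catalytic I2, MeOH, rt, stopped at mono-cleavage). The most congested acetal, flanked by acetyl and methyl, is expected to be lost first, which gives 3.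

Step 4 (twofold prenyl coupling on the chalcone). The risks are branched (reverse-prenyl) product at either site, slow coupling at the doubly ortho-substituted iodide, and protodehalogenation. The fallback sets out from 4 and 5 and comes back at 10. Each fragment is prenylated on its own under neutral Stille conditions with tributyl(3-methylbut-2-en-1-yl)stannane (Pd(PPh3)4, DMF, 90 °C) and purified. This gives the ketone 1-[2-hydroxy-4,6-bis(methoxymethoxy)-3-methyl-5-(3-methylbut-2-en-1-yl)phenyl]ethan-1-one F2 from 4 and the aldehyde 4-methoxy-3-(3-methylbut-2-en-1-yl)benzaldehyde F3 from 5. The two are condensed under the conditions of step 3, through the racemic aldol adduct 3-hydroxy-1-[2-hydroxy-4,6-bis(methoxymethoxy)-3-methyl-5-(3-methylbut-2-en-1-yl)phenyl]-3-[4-methoxy-3-(3-methylbut-2-en-1-yl)phenyl]propan-1-one F4, to give 10 directly; compounds 7 and 9 are bypassed.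

Step 5 (new catalytic oxa-Michael cyclisation). The risks are low conversion with the electron-rich ring B, or loss of ee through reversible ring opening. The fallback uses known chemistry, sets out from 10 and comes back at 11. Compound 10 is cyclised without stereocontrol (NaOAc, EtOH, reflux) to the racemic flavanone rac-5,7-bis(methoxymethoxy)-2-[4-methoxy-3-(3-methylbut-2-en-1-yl)phenyl]-8-methyl-6-(3-methylbut-2-en-1-yl)-2,3-dihydro-4H-chromen-4-one F5. This is resolved kinetically by Noyori–Ikariya-type asymmetric transfer hydrogenation (RuCl(p-cymene)[(R,R)-TsDPEN] 2 mol%, HCO2H/Et3N 5:2, EtOAc, rt, stopped near 55% conversion). By the usual model for aryl ketones this catalyst reduces the (2R)-ketone to the cis-alcohol (2R,4R)-5,7-bis(methoxymethoxy)-2-[4-methoxy-3-(3-methylbut-2-en-1-yl)phenyl]-8-methyl-6-(3-methylbut-2-en-1-yl)-3,4-dihydro-2H-chromen-4-ol F6, which is removed by chromatography. The unreacted (2S)-ketone is 11 (at most 50%, high ee; the catalyst antipode is swapped if the first run enriches the wrong ketone), and the route continues with step 6.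

**Further compounds**
F1 | step 1 | 1-[2,4,6-tris(methoxymethoxy)-3-methylphenyl]ethan-1-one | CC(=O)c1c(OCOC)cc(OCOC)c(C)c1OCOC
F2 | step 4 | 1-[2-hydroxy-4,6-bis(methoxymethoxy)-3-methyl-5-(3-methylbut-2-en-1-yl)phenyl]ethan-1-one | CC(=O)c1c(OCOC)c(CC=C(C)C)c(OCOC)c(C)c1O
F3 | step 4 | 4-methoxy-3-(3-methylbut-2-en-1-yl)benzaldehyde | COc1ccc(C=O)cc1CC=C(C)C
F4 | step 4 | 3-hydroxy-1-[2-hydroxy-4,6-bis(methoxymethoxy)-3-methyl-5-(3-methylbut-2-en-1-yl)phenyl]-3-[4-methoxy-3-(3-methylbut-2-en-1-yl)phenyl]propan-1-one (racemic) | COc1ccc(C(O)CC(=O)c2c(OCOC)c(CC=C(C)C)c(OCOC)c(C)c2O)cc1CC=C(C)C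
F5 | step 5 | rac-5,7-bis(methoxymethoxy)-2-[4-methoxy-3-(3-methylbut-2-en-1-yl)phenyl]-8-methyl-6-(3-methylbut-2-en-1-yl)-2,3-dihydro-4H-chromen-4-one | COc1ccc(C2CC(=O)c3c(OCOC)c(CC=C(C)C)c(OCOC)c(C)c3O2)cc1CC=C(C)C
F6 | step 5 | (2R,4R)-5,7-bis(methoxymethoxy)-2-[4-methoxy-3-(3-methylbut-2-en-1-yl)phenyl]-8-methyl-6-(3-methylbut-2-en-1-yl)-3,4-dihydro-2H-chromen-4-ol | COc1ccc([C@H]2C[C@@H](O)c3c(OCOC)c(CC=C(C)C)c(OCOC)c(C)c3O2)cc1CC=C(C)C
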